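Time comes first: green stops at 30 min and violet at 50 min. In the south-east run, target climbs from 3.5 % at 15.0 min to 13.2 % at 30.0 min. That is a factor of 3.77 when the time doubles, so I read target as growing about as time squared, an induction period.

| flask | substrate | partner | precatalyst | remark | time |
|---|---|---|---|---|---|
| south-east | 0.093 M | 0.084 M | 93 µM | run made earlier |  |
| green | 0.060 M | 0.0558 M | 50 µM |  | 30 min |
| violet | 0.093 M | 0.0558 M | 93 µM |  | 50 min |

south-east run (percent of the substrate charged)

| time / min | target / % | substrate / % |
|---|---|---|
| 2.00 | 0.4 | 100.2 |
| 6.00 | 0.5 | 99.2 |
| 10.0 | 1.8 | 98.4 |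
| 15.0 | 3.5 | 96.3 |
| 25.0 | 9.1 | 90.0 |
| 30.0 | 13.2 | 86.5 |

(scatter of a reading: 0.3 percentage points)

- no earlier run changes the charge of precatalyst; that part of a forecast is a guess

- which of the two ends with the higher amount of target, in percent of the substrate charged ("neither" if they lie within 2 percentage points) (green / violet / neither)
- target at the end, in percent of the substrate charged, green
- target at the end, in percent of the substrate charged, violet

I turn the question round: what must be true for green to draw level? Both flasks hold 0.0558 M of partner, so I set partner aside. Violet's lead is the squared time ratio times the precatalyst ratio times the substrate ratio: 3.33. The substrate ratio supposes a rate indifferent to substrate. The precatalyst ratio is a guess, since no earlier run varies that charge. A tie needs a lead near one, and this flask stands well above that.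

My own reckoning puts violet at 36.7 % by the square law, under the 60.0 % that partner, the limiting reagent, allows. Dividing by the lead puts green at 11.0 %. The gap of 26 percentage points is wider than the margin of 2 points.

The forecast says violet, with green at 6 % (2.5 % to 11 %) and violet at 26 % (16 % to 36 %): “Violet clearly ends higher.” Both its figures lie below mine.

The flask gives violet, with green at 8.77 % and violet at 28.0 %.

    substrate + free catalyst ⇌ catalyst intermediate A (K = 6.80 M⁻¹, k = 11.0 M⁻¹ s⁻¹)
    partner + catalyst intermediate A ⇌ catalyst intermediate B (K = 52.0 M⁻¹, k = 190 M⁻¹ s⁻¹)
    catalyst intermediate B ⇌ released group + catalyst intermediate C (K = 0.110 M, k = 19.0 s⁻¹)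
    catalyst intermediate C ⇌ catalyst intermediate D (K = 1.20, k = 0.940 s⁻¹)
    catalyst intermediate D → free catalyst + target (k = 13.0 s⁻¹)
    precatalyst → free catalyst (k = 2.50 × 10⁻⁴ s⁻¹)

That is a ratio of 3.19 against my lead of 3.33. The neighbour is green with 0.015 M of substrate, its other charges and its time held. Violet's lead over it reckons to 0.833, below one, so the same reckoning puts the neighbour ahead of violet. The neighbour reads 12.8 %, less than violet, and violet's real lead over it is 2.19.

The runs stem from a simulated flask with made-up constants, noise included.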